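## Retrosynthetic overview

1. Target 19 ⇐ global hydrogenolysis of the dodeca-O-benzyl bromo trimer 18 ⇐ Friedel–Crafts union of C4 of the upper-unit flavan-3,4-diol 10 with C8 of the upper ring A of dimer 17.
2. Dimer 17 ⇐ 4β→6 coupling of the epicatechin-derived C4 ether 16 with C8-bromo-capped catechin 13; all rings of the middle and lower units are bought intact in (−)-epicatechin and (+)-catechin.
3. Diol 10 ⇐ C3–C4 bond of ring C of the upper unit by reductive pinacol union of the two aldehyde carbons of dialdehyde 9; O1–C2 comes from a Mitsunobu inversion of (S)-mandelate 4 with salicylaldehyde 6.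
4. Enabling feature: in ring C of the upper unit, C3 is a carbinol carbon and its neighbour C4 is a benzylic carbon on the phloroglucinol-type ring A, ortho/para to the oxygens on C5, C7 and C8a (O1). Both map onto formyl carbons, and a C4–OH left by their union ionizes easily and is replaced by C8 of the middle unit trans to the 3-OH.
5. Ring order: rings A and B of the upper unit enter as arenes, ring C of the upper unit is the only ring built (step 7); the two interflavan bonds follow (steps 12 and 13).

Key step: step 7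

Remark: Cp2TiPh is taken as a separately prepared THF stock solution (from Cp2TiCl2, i-PrMgCl, then PhMgBr), and compounds 1, 5, 11 and 14 are taken as purchased.

## Route

Step 1
Reactants: 1 4-bromo-1,2-bis(benzyloxy)benzene
Product: 3 methyl 2-[3,4-bis(benzyloxy)phenyl]-2-oxoacetate, via 3,4-bis(benzyloxy)phenyllithium 2 (not isolated)
Conditions: n-BuLi, THF, −78 °C; cannulated into dimethyl oxalate (3 equiv), THF, −78 °C; aq. NH4Cl
Reagents that add atoms: dimethyl oxalate, COC(=O)C(=O)OC
Why: Bromine–lithium exchange gives aryllithium 2, which is acylated only once by excess dimethyl oxalate under inverse addition because the tetrahedral adduct persists at −78 °C until work-up; no stereocenter is formed.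

Step 2
Reactants: 3 methyl 2-[3,4-bis(benzyloxy)phenyl]-2-oxoacetate
Product: 4 methyl (S)-2-[3,4-bis(benzyloxy)phenyl]-2-hydroxyacetate
Conditions: RuCl(p-cymene)[(R,R)-TsDPEN] (1 mol %), HCO2H/Et3N (5:2), DMF, rt
Reagents that add atoms: none
Why: Asymmetric transfer hydrogenation of an aryl glyoxylate is an established route to mandelates, and with the (R,R)-ligand the aryl-directed hydride delivery should give the (S)-carbinol, the precursor of C2 of the upper unit (the antipodal ligand is at hand should the sense be opposite).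

Step 3
Reactants: 5 3,5-bis(benzyloxy)phenol
Product: 6 4,6-bis(benzyloxy)-2-hydroxybenzaldehyde
Conditions: MgCl2, Et3N, paraformaldehyde, MeCN, reflux; 1 M HCl
Reagents that add atoms: paraformaldehyde (as formaldehyde), C=O
Why: Magnesium-phenoxide-directed ortho-formylation (hydroxymethylation, then hydride transfer to a second formaldehyde) attacks only a position ortho to the free OH, and the two ortho positions of 5 are equivalent; no stereocenter is formed.

Step 4
Reactants: 6 4,6-bis(benzyloxy)-2-hydroxybenzaldehyde; 4 methyl (S)-2-[3,4-bis(benzyloxy)phenyl]-2-hydroxyacetate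
Product: 7 methyl (R)-2-[3,5-bis(benzyloxy)-2-formylphenoxy]-2-[3,4-bis(benzyloxy)phenyl]acetate
Conditions: PPh3, DIAD, toluene, 0 °C to rt
Reagents that add atoms: none
Why: In this Mitsunobu etherification the acidic salicylaldehyde-type phenol displaces the oxyphosphonium of the α-hydroxy ester by SN2 with inversion (the ester group disfavours ionization), so (S)-4 gives the (R)-aryl ether and fixes C2 of the upper unit.

Step 5
Reactants: 7 methyl (R)-2-[3,5-bis(benzyloxy)-2-formylphenoxy]-2-[3,4-bis(benzyloxy)phenyl]acetate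
Product: 8 (R)-2-[3,5-bis(benzyloxy)-2-(hydroxymethyl)phenoxy]-2-[3,4-bis(benzyloxy)phenyl]ethan-1-ol
Conditions: LiBH4, THF, 0 °C to rt; aq. NH4Cl
Reagents that add atoms: none
Why: Borohydride reduction takes both the aryl aldehyde and the activated α-aryloxy ester to primary alcohols under conditions too weakly basic to enolize the ester, so the (R) center is retained.

Step 6
Reactants: 8 (R)-2-[3,5-bis(benzyloxy)-2-(hydroxymethyl)phenoxy]-2-[3,4-bis(benzyloxy)phenyl]ethan-1-ol
Product: 9 (R)-2-[3,5-bis(benzyloxy)-2-formylphenoxy]-2-[3,4-bis(benzyloxy)phenyl]acetaldehyde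
Conditions: Dess–Martin periodinane (2.5 equiv), pyridine, CH2Cl2, 0 °C; used at once
Reagents that add atoms: none
Why: Buffered Dess–Martin oxidation converts both primary alcohols into aldehydes under neutral, non-enolizing conditions, which is needed because the α-aryl-α-aryloxy aldehyde is configurationally labile; the C2 center is not touched.

Step 7
Reactants: 9 (R)-2-[3,5-bis(benzyloxy)-2-formylphenoxy]-2-[3,4-bis(benzyloxy)phenyl]acetaldehyde
Product: 10 (2R,3R,4S)-5,7-bis(benzyloxy)-2-[3,4-bis(benzyloxy)phenyl]chromane-3,4-diol (3-OH cis to the 2-aryl group, 4-OH trans to the 3-OH)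
Conditions: Cp2TiPh (2.4 equiv, THF stock solution), THF, −78 to 0 °C, slow addition of 9 (final 0.01 M); aq. K2CO3
Reagents that add atoms: none
Why: Cp2TiPh (trivalent titanium) binds each formyl oxygen and transfers one electron, the aryl aldehyde being reduced first, to give titanoxy ketyl radicals whose intramolecular coupling joins the two formerly electrophilic carbons C3 and C4 and gives the vicinal diol on hydrolysis. The closest known reaction type is the trans-selective intramolecular pinacol cyclization of 1,6-dialdehydes with monomeric trivalent titanocene reagents. Ring C, six-membered, is closed by ketyl–ketyl recombination, equivalent to a 6-exo-trig attack of the C4 ketyl on the C3 carbonyl carbon. The titanoxy group on C4 should go pseudo-axial to avoid the peri benzyloxy group on C5, the titanoxy group on C3 then goes anti (axial) to it so that the two bulky, unbridged Cp2Ti(Ph)O groups stay apart, and the 2-aryl group stays equatorial; C3 is therefore set cis to the aryl group by the C2 stereocenter through the chair-like transition state, and C4 is set trans to C3. The step needs cyclization over intermolecular coupling (high dilution, slow addition), trans- over cis-diol (a non-bridging titanium reductant instead of a chelating one) and survival of the enolizable C2 center (neutral, cold, non-basic medium).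

Step 8
Reactants: 11 (+)-catechin
Product: 12 5,7,3',4'-tetra-O-benzyl-(+)-catechin
Conditions: BnBr (4.4 equiv), K2CO3, DMF, 0 °C to rt
Reagents that add atoms: benzyl bromide, BrCc1ccccc1
Why: Williamson benzylation with K2CO3 alkylates the four phenols and leaves the far less acidic secondary 3-OH free; the stereocenters are not touched.

Step 9
Reactants: 12 5,7,3',4'-tetra-O-benzyl-(+)-catechin
Product: 13 8-bromo-5,7,3',4'-tetra-O-benzyl-(+)-catechin
Conditions: NBS (1.0 equiv), CH2Cl2, −78 °C to rt
Reagents that add atoms: N-bromosuccinimide, O=C1CCC(=O)N1Br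
Why: Electrophilic aromatic bromination of the phloroglucinol-type ring A occurs at C8, the more accessible and more nucleophilic position, and caps it so that only C6 remains for the later coupling.

Step 10
Reactants: 14 (−)-epicatechin
Product: 15 5,7,3',4'-tetra-O-benzyl-(−)-epicatechin
Conditions: BnBr (4.4 equiv), K2CO3, DMF, 0 °C to rt
Reagents that add atoms: benzyl bromide, BrCc1ccccc1
Why: Williamson benzylation of the four phenols as in step 8, with the 3-OH and both stereocenters untouched.

Step 11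
Reactants: 15 5,7,3',4'-tetra-O-benzyl-(−)-epicatechin
Product: 16 4β-(2-ethoxyethoxy)-5,7,3',4'-tetra-O-benzyl-(−)-epicatechin (4-alkoxy group trans to the 3-OH)
Conditions: DDQ (2 equiv), 2-ethoxyethanol, CH2Cl2, rt
Reagents that add atoms: 2-ethoxyethanol, CCOCCO
Why: DDQ abstracts hydride from the benzylic C4 to give the ring-A-stabilized cation, a standard oxidation of benzylated flavan-3-ols, and the alcohol adds trans to the axial 3-OH of the 2,3-cis scaffold, which sets C4 as 4β.

Step 12
Reactants: 16 4β-(2-ethoxyethoxy)-5,7,3',4'-tetra-O-benzyl-(−)-epicatechin; 13 8-bromo-5,7,3',4'-tetra-O-benzyl-(+)-catechin (3 equiv, excess recovered)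
Product: 17 5,7,3',4'-tetra-O-benzylepicatechin-(4β→6)-8-bromo-5,7,3',4'-tetra-O-benzylcatechin
Conditions: TMSOTf (0.2 equiv), CH2Cl2, −78 to −40 °C
Reagents that add atoms: none
Why: Lewis-acid ionization of the C4 ether of 16 and Friedel–Crafts attack by C6, the only free ring A position of bromo-capped 13, from the face trans to the 3-OH gives the 4β→6 interflavan bond and sets C4 of the middle unit.

Step 13
Reactants: 10 (2R,3R,4S)-5,7-bis(benzyloxy)-2-[3,4-bis(benzyloxy)phenyl]chromane-3,4-diol; 17 5,7,3',4'-tetra-O-benzylepicatechin-(4β→6)-8-bromo-5,7,3',4'-tetra-O-benzylcatechin (1.5 equiv, excess recovered)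
Product: 18 5,7,3',4'-tetra-O-benzylepicatechin-(4β→8)-5,7,3',4'-tetra-O-benzylepicatechin-(4β→6)-8-bromo-5,7,3',4'-tetra-O-benzylcatechin
Conditions: BF3·OEt2 (0.2 equiv), 4 Å molecular sieves, CH2Cl2, −78 to −30 °C, slow addition of 10 to 17
Reagents that add atoms: none
Why: The C4–OH of 10, benzylic to a ring with three donor oxygens, ionizes under catalytic Lewis acid and the cation is captured in a Friedel–Crafts reaction by C8 of the upper ring A of 17 (more nucleophilic and accessible than its C6) anti to the axial 3-OH, which sets the new C4 center as 4β whatever the configuration of the departing hydroxyl.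

Step 14
Reactants: 18 5,7,3',4'-tetra-O-benzylepicatechin-(4β→8)-5,7,3',4'-tetra-O-benzylepicatechin-(4β→6)-8-bromo-5,7,3',4'-tetra-O-benzylcatechin
Product: 19 arecatannin B1
Conditions: H2 (1 atm), Pd(OH)2/C, Et3N (1.5 equiv), THF/MeOH/H2O, rt; Sephadex LH-20
Reagents that add atoms: none
Why: Hydrogenolysis over Pd(OH)2/C cleaves all twelve benzyl ethers and the aryl C–Br bond, with Et3N buffering the HBr so that the acid-labile interflavan bonds survive; no stereocenter is touched.

## Compound list

1 | 4-bromo-1,2-bis(benzyloxy)benzene | Brc1ccc(OCc2ccccc2)c(OCc2ccccc2)c1 | starting material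
2 | 3,4-bis(benzyloxy)phenyllithium | [Li]c1ccc(OCc2ccccc2)c(OCc2ccccc2)c1 | intermediate (not isolated)
3 | methyl 2-[3,4-bis(benzyloxy)phenyl]-2-oxoacetate | COC(=O)C(=O)c1ccc(OCc2ccccc2)c(OCc2ccccc2)c1 | intermediate
4 | methyl (S)-2-[3,4-bis(benzyloxy)phenyl]-2-hydroxyacetate | COC(=O)[C@@H](O)c1ccc(OCc2ccccc2)c(OCc2ccccc2)c1 | intermediate
5 | 3,5-bis(benzyloxy)phenol | Oc1cc(OCc2ccccc2)cc(OCc2ccccc2)c1 | starting material
6 | 4,6-bis(benzyloxy)-2-hydroxybenzaldehyde | O=Cc1c(O)cc(OCc2ccccc2)cc1OCc1ccccc1 | intermediate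
7 | methyl (R)-2-[3,5-bis(benzyloxy)-2-formylphenoxy]-2-[3,4-bis(benzyloxy)phenyl]acetate | O=Cc1c(OCc2ccccc2)cc(OCc2ccccc2)cc1O[C@H](c1ccc(OCc2ccccc2)c(OCc2ccccc2)c1)C(=O)OC | intermediate
8 | (R)-2-[3,5-bis(benzyloxy)-2-(hydroxymethyl)phenoxy]-2-[3,4-bis(benzyloxy)phenyl]ethan-1-ol | OCc1c(OCc2ccccc2)cc(OCc2ccccc2)cc1O[C@H](c1ccc(OCc2ccccc2)c(OCc2ccccc2)c1)CO | intermediate
9 | (R)-2-[3,5-bis(benzyloxy)-2-formylphenoxy]-2-[3,4-bis(benzyloxy)phenyl]acetaldehyde | O=Cc1c(OCc2ccccc2)cc(OCc2ccccc2)cc1O[C@H](c1ccc(OCc2ccccc2)c(OCc2ccccc2)c1)C=O | intermediate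
10 | (2R,3R,4S)-5,7-bis(benzyloxy)-2-[3,4-bis(benzyloxy)phenyl]chromane-3,4-diol (2,3-cis, 3,4-trans) | c1ccccc1COc1cc(OCc2ccccc2)c2c(c1)O[C@H](c1ccc(OCc3ccccc3)c(OCc3ccccc3)c1)[C@H](O)[C@H]2O | intermediate
11 | (+)-catechin, (2R,3S) | Oc1cc(O)c2c(c1)O[C@H](c1ccc(O)c(O)c1)[C@@H](O)C2 | starting material
12 | 5,7,3',4'-tetra-O-benzyl-(+)-catechin | c1ccccc1COc1cc(OCc2ccccc2)c2c(c1)O[C@H](c1ccc(OCc3ccccc3)c(OCc3ccccc3)c1)[C@@H](O)C2 | intermediate
13 | 8-bromo-5,7,3',4'-tetra-O-benzyl-(+)-catechin | c1ccccc1COc1cc(OCc2ccccc2)c2c(c1Br)O[C@H](c1ccc(OCc3ccccc3)c(OCc3ccccc3)c1)[C@@H](O)C2 | intermediate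
14 | (−)-epicatechin, (2R,3R) | Oc1cc(O)c2c(c1)O[C@H](c1ccc(O)c(O)c1)[C@H](O)C2 | starting material
15 | 5,7,3',4'-tetra-O-benzyl-(−)-epicatechin | c1ccccc1COc1cc(OCc2ccccc2)c2c(c1)O[C@H](c1ccc(OCc3ccccc3)c(OCc3ccccc3)c1)[C@H](O)C2 | intermediate
16 | 4β-(2-ethoxyethoxy)-5,7,3',4'-tetra-O-benzyl-(−)-epicatechin (2,3-cis, 3,4-trans) | c1ccccc1COc1cc(OCc2ccccc2)c2c(c1)O[C@H](c1ccc(OCc3ccccc3)c(OCc3ccccc3)c1)[C@H](O)[C@H]2OCCOCC | intermediate
17 | 5,7,3',4'-tetra-O-benzylepicatechin-(4β→6)-8-bromo-5,7,3',4'-tetra-O-benzylcatechin | c1ccccc1COc1cc(OCc2ccccc2)c2c(c1)O[C@H](c1ccc(OCc3ccccc3)c(OCc3ccccc3)c1)[C@H](O)[C@H]2c1c(OCc2ccccc2)c(Br)c2c(c1OCc1ccccc1)C[C@H](O)[C@@H](c1ccc(OCc3ccccc3)c(OCc3ccccc3)c1)O2 | intermediate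
18 | 5,7,3',4'-tetra-O-benzylepicatechin-(4β→8)-5,7,3',4'-tetra-O-benzylepicatechin-(4β→6)-8-bromo-5,7,3',4'-tetra-O-benzylcatechin | c1ccccc1COc1cc(OCc2ccccc2)c2c(c1)O[C@H](c1ccc(OCc3ccccc3)c(OCc3ccccc3)c1)[C@H](O)[C@H]2c1c(OCc2ccccc2)cc(OCc2ccccc2)c2c1O[C@H](c1ccc(OCc3ccccc3)c(OCc3ccccc3)c1)[C@H](O)[C@H]2c1c(OCc2ccccc2)c(Br)c2c(c1OCc1ccccc1)C[C@H](O)[C@@H](c1ccc(OCc3ccccc3)c(OCc3ccccc3)c1)O2 | intermediate
19 | arecatannin B1, epicatechin-(4β→8)-epicatechin-(4β→6)-catechin | Oc1cc(O)c2c(c1)O[C@H](c1ccc(O)c(O)c1)[C@H](O)[C@H]2c1c(O)cc(O)c2c1O[C@H](c1ccc(O)c(O)c1)[C@H](O)[C@H]2c1c(O)cc2c(c1O)C[C@H](O)[C@@H](c1ccc(O)c(O)c1)O2 | target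

## Step count and risks

Total step count: 14. Longest linear sequence: 8 steps (steps 1, 2, 4, 5, 6, 7, 13, 14).

Step 7. The ketyl coupling may take the bridged course that places the 3-oxygen trans to the 2-aryl group, or C2 may epimerize by enolization of the α-aryloxy aldehyde before the ring closes. The fallback gives up the de novo ring closure and takes the upper unit from the chiral pool. A second portion of 16 is ionized with TMSOTf in CH2Cl2 at −78 °C in the presence of excess 17, which attacks through C8 of its upper ring A trans to the 3-OH. This sets out from 16 and 17 and comes back to the route at 18; no compound outside the list is made (F0).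

Step 13. The cation from 10 may be consumed by self-condensation through the free C6 and C8 positions of its own ring A, or may attack C6 instead of C8 of 17, and the valuable dimer is then lost. The fallback reverses the order of assembly so that each cation meets a cheap monomer in large excess. Diol 10 is coupled with excess 15 (catalytic BF3·OEt2, CH2Cl2, −78 °C) to give 5,7,3',4'-tetra-O-benzylepicatechin-(4β→8)-5,7,3',4'-tetra-O-benzylepicatechin F1. Its lower unit is oxidized at C4 with DDQ and 2-ethoxyethanol to the dimeric 4β-(2-ethoxyethoxy) ether F2, and F2 is coupled with excess 13 under TMSOTf at C6. This sets out from 10, 15 and 13 and comes back to the route at 18.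

Step 4. The hydrogen-bonded, doubly ortho-substituted phenol may attack the oxyphosphonium too slowly, so that the activated mandelate ionizes or eliminates and the inversion is incomplete. The fallback sets the C2 center by catalyst control instead of substitution. Keto ester 3 is condensed with TsNHNH2 in MeOH to methyl 2-[3,4-bis(benzyloxy)phenyl]-2-(tosylhydrazono)acetate F3. DBU in CH2Cl2 converts this into methyl 2-diazo-2-[3,4-bis(benzyloxy)phenyl]acetate F4. The carbene from F4 is inserted into the O–H bond of 6 with PdCl2(PhCN)2, a chiral spiro-bis(oxazoline) ligand and NaB[3,5-(CF3)2C6H3]4, the ligand antipode being chosen for the (R) product. This sets out from 3 and 6 and comes back to the route at 7.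

## Further compounds

F0 | step 7 | none | none
F1 | step 13 | 5,7,3',4'-tetra-O-benzylepicatechin-(4β→8)-5,7,3',4'-tetra-O-benzylepicatechin | c1ccccc1COc1cc(OCc2ccccc2)c2c(c1)O[C@H](c1ccc(OCc3ccccc3)c(OCc3ccccc3)c1)[C@H](O)[C@H]2c1c(OCc2ccccc2)cc(OCc2ccccc2)c2c1O[C@H](c1ccc(OCc3ccccc3)c(OCc3ccccc3)c1)[C@H](O)C2
F2 | step 13 | 5,7,3',4'-tetra-O-benzylepicatechin-(4β→8)-4β-(2-ethoxyethoxy)-5,7,3',4'-tetra-O-benzylepicatechin | c1ccccc1COc1cc(OCc2ccccc2)c2c(c1)O[C@H](c1ccc(OCc3ccccc3)c(OCc3ccccc3)c1)[C@H](O)[C@H]2c1c(OCc2ccccc2)cc(OCc2ccccc2)c2c1O[C@H](c1ccc(OCc3ccccc3)c(OCc3ccccc3)c1)[C@H](O)[C@H]2OCCOCC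
F3 | step 4 | methyl 2-[3,4-bis(benzyloxy)phenyl]-2-(tosylhydrazono)acetate (E/Z mixture) | COC(=O)C(=NNS(=O)(=O)c1ccc(C)cc1)c1ccc(OCc2ccccc2)c(OCc2ccccc2)c1
F4 | step 4 | methyl 2-diazo-2-[3,4-bis(benzyloxy)phenyl]acetate | COC(=O)C(=[N+]=[N-])c1ccc(OCc2ccccc2)c(OCc2ccccc2)c1
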